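**Plan**

- Retrosynthesis: the chroman is opened at O1–C8a (aryl C–O coupling) and at C3–C4 (benzyl metal + epoxide). C2–C1' is then cut to a lactic acid acetal enolate and the complete side-chain iodide. The iodide is cut at C1'–C2' (one-carbon homologation), C11'=C12' (cross-metathesis) and C9'–C10' (allylation), back to geranyl acetate.
- Forward: geranyl acetate is oxidised at its E-methyl group, allylated, prenylated and homologated to iodide 16. 16 is joined to dioxolanone 3; the adduct is reduced to a diol, closed to an epoxide and opened by a benzylic copper reagent. The dihydropyran ring, the only ring made, is closed last.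
- Enabling feature: C2 carries the ring oxygen O1, a methyl group and two methylene arms (C3 and C1'). It is therefore the α-carbon of an α-alkylated lactic acid whose carboxyl carbon becomes C3.
- Stereochemistry: C2 (R) comes from (S)-lactic acid by enolate alkylation with retention, relayed through the tert-butyl acetal carbon. C9' (R) comes from a reagent-controlled allylboration. Both E alkenes are inherited from geranyl acetate.

Key step: step 12

Remark: (+)-Ipc2BOMe is taken to be the B-methoxydiisopinocampheylborane made from (−)-α-pinene.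

**Route**

Step 1
Reactants: 1 (S)-lactic acid; 2 pivalaldehyde
Product: 3 (2S,5S)-2-tert-butyl-5-methyl-1,3-dioxolan-4-one
Conditions: TsOH·H2O (cat.), H2SO4 (cat.), pentane, reflux, Dean–Stark; crystallisation from Et2O/pentane, −78 °C
Reagents that add atoms: none
Why: Acid-catalysed acetalisation with azeotropic removal of water should favour the cis acetal, whose new acetal stereocentre (2S) is set relative to the lactate carbon and which is freed from the trans isomer by low-temperature crystallisation.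

Step 2
Reactants: 4 geranyl acetate
Product: 5 (2E,6E)-8-hydroxy-3,7-dimethylocta-2,6-dien-1-yl acetate
Conditions: SeO2 (cat.), t-BuOOH, salicylic acid (cat.), CH2Cl2, 0 °C to rt
Reagents that add atoms: selenium dioxide, O=[Se]=O (oxygen carrier); tert-butyl hydroperoxide, CC(C)(C)OO (terminal oxidant)
Why: Riley allylic oxidation (ene reaction, then [2,3]-sigmatropic shift) should hit the E-methyl group of the electron-rich terminal alkene, the 2,3-alkene being deactivated by the allylic acetate, so that the 6E geometry is defined; any aldehyde 6 formed by over-oxidation is carried into step 3.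

Step 3
Reactants: 5 (2E,6E)-8-hydroxy-3,7-dimethylocta-2,6-dien-1-yl acetate
Product: 6 (2E,6E)-3,7-dimethyl-8-oxoocta-2,6-dien-1-yl acetate
Conditions: MnO2, CH2Cl2, rt
Reagents that add atoms: none
Why: MnO2 oxidises allylic alcohols selectively to enals under neutral conditions, so the acetate and both E alkenes should be untouched.

Step 4
Reactants: 6 (2E,6E)-3,7-dimethyl-8-oxoocta-2,6-dien-1-yl acetate
Product: 8 (2E,6E,8R)-8-hydroxy-3,7-dimethylundeca-2,6,10-trien-1-yl acetate, via diisopinocampheylborinate ester 7 (not isolated)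
Conditions: (+)-Ipc2BOMe, allylMgBr, Et2O, −78 °C to rt; then 6, −78 °C; then NaBO3·4H2O, THF/H2O, rt
Reagents that add atoms: allylmagnesium bromide, C=CC[Mg]Br
Why: Brown allylboration through a closed chair transition state: the B-allyl reagent of the (−)-α-pinene series should add to the Re face of the enal and set C8 as (R), and the mild perborate oxidation of borinate 7 spares the acetate.

Step 5
Reactants: 8 (2E,6E,8R)-8-hydroxy-3,7-dimethylundeca-2,6,10-trien-1-yl acetate
Product: 9 (2E,6E,8R)-8-(tert-butyldimethylsilyloxy)-3,7-dimethylundeca-2,6,10-trien-1-yl acetate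
Conditions: TBSCl, imidazole, DMF, rt
Reagents that add atoms: tert-butyldimethylsilyl chloride, CC(C)(C)[Si](C)(C)Cl
Why: Standard silylation of the only free hydroxyl group, needed to mask the C8 oxygen against the later base, hydride and sulfonylation steps.

Step 6
Reactants: 9 (2E,6E,8R)-8-(tert-butyldimethylsilyloxy)-3,7-dimethylundeca-2,6,10-trien-1-yl acetate
Product: 10 (2E,6E,8R)-8-(tert-butyldimethylsilyloxy)-3,7,11-trimethyldodeca-2,6,10-trien-1-yl acetate
Conditions: 2-methylbut-2-ene (large excess), second-generation Grubbs catalyst (H2IMes)(PCy3)Cl2Ru=CHPh (cat.), CH2Cl2, 40 °C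
Reagents that add atoms: 2-methylbut-2-ene, CC=C(C)C
Why: Olefin cross-metathesis: only the monosubstituted alkene engages the ruthenium carbene, the trisubstituted alkenes are inert, and the excess of 2-methylbut-2-ene turns the allyl group into the prenyl terminus with loss of propene.

Step 7
Reactants: 10 (2E,6E,8R)-8-(tert-butyldimethylsilyloxy)-3,7,11-trimethyldodeca-2,6,10-trien-1-yl acetate
Product: 11 (2E,6E,8R)-8-(tert-butyldimethylsilyloxy)-3,7,11-trimethyldodeca-2,6,10-trien-1-ol
Conditions: K2CO3 (cat.), MeOH, rt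
Reagents that add atoms: none
Why: Base-catalysed transesterification removes the acetate without touching the secondary silyl ether.

Step 8
Reactants: 11 (2E,6E,8R)-8-(tert-butyldimethylsilyloxy)-3,7,11-trimethyldodeca-2,6,10-trien-1-ol
Product: 12 (2E,6E,8R)-8-(tert-butyldimethylsilyloxy)-3,7,11-trimethyldodeca-2,6,10-trienal
Conditions: MnO2, CH2Cl2, rt
Reagents that add atoms: none
Why: Allylic oxidation with MnO2 gives the E enal without migration or isomerisation of the 2,3-alkene.

Step 9
Reactants: 12 (2E,6E,8R)-8-(tert-butyldimethylsilyloxy)-3,7,11-trimethyldodeca-2,6,10-trienal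
Product: 13 (3E,7E,9R)-9-(tert-butyldimethylsilyloxy)-4,8,12-trimethyltrideca-1,3,7,11-tetraene
Conditions: Ph3PCH3Br, n-BuLi, THF, 0 °C; then 12, −78 °C to rt
Reagents that add atoms: methyltriphenylphosphonium bromide, C[P+](c1ccccc1)(c1ccccc1)c1ccccc1.[Br-]
Why: Wittig methylenation of the enal with the non-stabilised ylide gives the terminal 1,3-diene, the first half of a well-established one-carbon homologation of an allylic alcohol.

Step 10
Reactants: 13 (3E,7E,9R)-9-(tert-butyldimethylsilyloxy)-4,8,12-trimethyltrideca-1,3,7,11-tetraene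
Product: 15 (3E,7E,9R)-9-(tert-butyldimethylsilyloxy)-4,8,12-trimethyltrideca-3,7,11-trien-1-ol, via alkyldisiamylborane 14 (not isolated)
Conditions: Sia2BH (from BH3·THF and 2-methylbut-2-ene), THF, 0 °C; then NaOH, H2O2, 0 °C to rt
Reagents that add atoms: hydrogen peroxide, OO
Why: Hydroboration–oxidation with the bulky disiamylborane should select the monosubstituted terminus of the diene over the three trisubstituted alkenes and place oxygen on C1 (anti-Markovnikov).

Step 11
Reactants: 15 (3E,7E,9R)-9-(tert-butyldimethylsilyloxy)-4,8,12-trimethyltrideca-3,7,11-trien-1-ol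
Product: 16 (3E,7E,9R)-9-(tert-butyldimethylsilyloxy)-1-iodo-4,8,12-trimethyltrideca-3,7,11-triene
Conditions: I2, PPh3, imidazole, CH2Cl2, 0 °C to rt
Reagents that add atoms: iodine, II
Why: Appel-type iodination converts the primary alcohol into the iodide by SN2 displacement of the oxyphosphonium group under neutral conditions that spare the silyl ether.

Step 12
Reactants: 3 (2S,5S)-2-tert-butyl-5-methyl-1,3-dioxolan-4-one (in excess); 16 (3E,7E,9R)-9-(tert-butyldimethylsilyloxy)-1-iodo-4,8,12-trimethyltrideca-3,7,11-triene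
Product: 18 (2S,5R)-2-tert-butyl-5-methyl-5-[(3E,7E,9R)-9-(tert-butyldimethylsilyloxy)-4,8,12-trimethyltrideca-3,7,11-trien-1-yl]-1,3-dioxolan-4-one, via lithium enolate 17 (not isolated)
Conditions: LiN(iPr)2, THF, −78 °C; then 16, DMPU, −78 to −30 °C
Reagents that add atoms: none
Why: Deprotonation of 3 at C5 by lithium diisopropylamide gives the planar lithium enolate 17, in which the lactate stereocentre is erased while the acetal carbon keeps its (S) configuration, and SN2 attack of the enolate carbon on the primary iodide forms the bond that becomes C2–C1' of the chroman. The closest known reaction type is the alkylation of 2-tert-butyl-1,3-dioxolan-4-one enolates of α-hydroxy acids with alkyl halides (self-regeneration of a stereocentre). No ring is closed. The one new stereocentre, the quaternary C5, is controlled by the tert-butyl group on the acetal carbon, which blocks its own face so that the electrophile enters trans to it, replacing the former C–H bond with retention and giving (5R). The step needs diastereofacial selectivity, C- over O-alkylation and substitution over E2 elimination of the homoallylic iodide: the first is secured by the tert-butyl acetal, the second by the lithium counter-ion and the soft iodide, the third by the low temperature, the dipolar cosolvent and the use of the inexpensive enolate in excess.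

Step 13
Reactants: 18 (2S,5R)-2-tert-butyl-5-methyl-5-[(3E,7E,9R)-9-(tert-butyldimethylsilyloxy)-4,8,12-trimethyltrideca-3,7,11-trien-1-yl]-1,3-dioxolan-4-one
Product: 19 (2R,5E,9E,11R)-11-(tert-butyldimethylsilyloxy)-2,6,10,14-tetramethylpentadeca-5,9,13-triene-1,2-diol
Conditions: LiAlH4, Et2O, 0 °C
Reagents that add atoms: none
Why: Hydride reduction of the lactone carbonyl to the primary alcohol opens the acetal, the released pivalaldehyde being reduced to neopentyl alcohol, while the quaternary carbinol carbon is not involved and keeps its configuration.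

Step 14
Reactants: 19 (2R,5E,9E,11R)-11-(tert-butyldimethylsilyloxy)-2,6,10,14-tetramethylpentadeca-5,9,13-triene-1,2-diol
Product: 21 (2R)-2-methyl-2-[(3E,7E,9R)-9-(tert-butyldimethylsilyloxy)-4,8,12-trimethyltrideca-3,7,11-trien-1-yl]oxirane, via primary tosylate 20 (not isolated)
Conditions: TsCl, Et3N, DMAP (cat.), CH2Cl2, 0 °C; then K2CO3, MeOH, rt
Reagents that add atoms: none
Why: Selective sulfonylation of the primary hydroxyl followed by intramolecular Williamson displacement (3-exo-tet) by the tertiary alkoxide closes the oxirane at the CH2 carbon, so the quaternary centre is retained as (R).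

Step 15
Reactants: 22 4-bromo-3,5-dimethylphenol
Product: 23 (4-bromo-3,5-dimethylphenoxy)triisopropylsilane
Conditions: TIPSCl, imidazole, DMF, rt
Reagents that add atoms: triisopropylsilyl chloride, CC(C)[Si](Cl)(C(C)C)C(C)C
Why: Silylation of the phenol with the bulky triisopropylsilyl group gives an ether that should survive radical bromination, Grignard formation and carbonate base and that shields the ring positions next to oxygen.

Step 16
Reactants: 23 (4-bromo-3,5-dimethylphenoxy)triisopropylsilane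
Product: 24 [4-bromo-3-(bromomethyl)-5-methylphenoxy]triisopropylsilane
Conditions: NBS (1 equiv), AIBN (cat.), PhCF3, 80 °C
Reagents that add atoms: N-bromosuccinimide, O=C1CCC(=O)N1Br
Why: Wohl–Ziegler bromination with one equivalent of NBS under radical initiation should brominate one of the two equivalent benzylic methyl groups, ring bromination being disfavoured in the non-polar medium and by the flanking silyl ether.

Step 17
Reactants: 24 [4-bromo-3-(bromomethyl)-5-methylphenoxy]triisopropylsilane (in excess); 21 (2R)-2-methyl-2-[(3E,7E,9R)-9-(tert-butyldimethylsilyloxy)-4,8,12-trimethyltrideca-3,7,11-trien-1-yl]oxirane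
Product: 26 (3R,6E,10E,12R)-1-[2-bromo-3-methyl-5-(triisopropylsilyloxy)phenyl]-12-(tert-butyldimethylsilyloxy)-3,7,11,15-tetramethylhexadeca-6,10,14-trien-3-ol, via benzylmagnesium bromide 25 (not isolated)
Conditions: Mg, Et2O, 0 °C (slow addition of 24); then CuI (cat.), 21, THF, −30 to 0 °C
Reagents that add atoms: none
Why: Magnesium inserts into the benzylic C–Br bond far faster than into the aryl C–Br bond, and the copper-catalysed SN2 opening of the 2,2-disubstituted epoxide at its CH2 carbon forms C3–C4 without touching the tertiary carbinol stereocentre.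

Step 18
Reactants: 26 (3R,6E,10E,12R)-1-[2-bromo-3-methyl-5-(triisopropylsilyloxy)phenyl]-12-(tert-butyldimethylsilyloxy)-3,7,11,15-tetramethylhexadeca-6,10,14-trien-3-ol
Product: 27 (2R)-2-[(3E,7E,9R)-9-(tert-butyldimethylsilyloxy)-4,8,12-trimethyltrideca-3,7,11-trien-1-yl]-2,8-dimethyl-6-(triisopropylsilyloxy)-3,4-dihydro-2H-chromene
Conditions: Pd(OAc)2 (cat.), 2-(di-tert-butylphosphino)-1,1'-binaphthyl (cat.), Cs2CO3, toluene, 80 °C
Reagents that add atoms: none
Why: Buchwald–Hartwig-type intramolecular etherification: oxidative addition of zerovalent palladium into the aryl bromide, exchange of bromide for the tertiary alkoxide (which has no hydrogen on its carbinol carbon for β-hydride elimination) and C–O reductive elimination close the six-membered dihydropyran ring with C2 untouched.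

Step 19
Reactants: 27 (2R)-2-[(3E,7E,9R)-9-(tert-butyldimethylsilyloxy)-4,8,12-trimethyltrideca-3,7,11-trien-1-yl]-2,8-dimethyl-6-(triisopropylsilyloxy)-3,4-dihydro-2H-chromene
Product: 28 sargachromanol C, (2R)-2-[(3E,7E,9R)-9-hydroxy-4,8,12-trimethyltrideca-3,7,11-trien-1-yl]-2,8-dimethyl-3,4-dihydro-2H-chromen-6-ol
Conditions: Bu4NF, AcOH, THF, 0 °C to rt, under argon
Reagents that add atoms: none
Why: Fluoride cleaves both the aryl triisopropylsilyl and the secondary tert-butyldimethylsilyl ether in one operation, the acetic acid buffer protecting the oxidation-prone hydroquinone monoether.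

**Compound list**

1 | (S)-lactic acid | C[C@H](O)C(=O)O | starting material
2 | pivalaldehyde | CC(C)(C)C=O | starting material
3 | (2S,5S)-2-tert-butyl-5-methyl-1,3-dioxolan-4-one | C[C@@H]1O[C@H](C(C)(C)C)OC1=O | intermediate
4 | geranyl acetate | CC(C)=CCC/C(C)=C/COC(C)=O | starting material
5 | (2E,6E)-8-hydroxy-3,7-dimethylocta-2,6-dien-1-yl acetate | CC(=O)OC/C=C(C)/CC/C=C(C)/CO | intermediate
6 | (2E,6E)-3,7-dimethyl-8-oxoocta-2,6-dien-1-yl acetate | CC(=O)OC/C=C(C)/CC/C=C(C)/C=O | intermediate
7 | (2E,6E,8R)-8-[bis(isopinocampheyl)boranyloxy]-3,7-dimethylundeca-2,6,10-trien-1-yl acetate | CC(=O)OC/C=C(C)/CC/C=C(C)/[C@H](OB([C@H]1C[C@H]2C[C@@H]([C@@H]1C)C2(C)C)[C@H]1C[C@H]2C[C@@H]([C@@H]1C)C2(C)C)CC=C | intermediate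
8 | (2E,6E,8R)-8-hydroxy-3,7-dimethylundeca-2,6,10-trien-1-yl acetate | CC(=O)OC/C=C(C)/CC/C=C(C)/[C@H](O)CC=C | intermediate
9 | (2E,6E,8R)-8-(tert-butyldimethylsilyloxy)-3,7-dimethylundeca-2,6,10-trien-1-yl acetate | CC(=O)OC/C=C(C)/CC/C=C(C)/[C@H](O[Si](C)(C)C(C)(C)C)CC=C | intermediate
10 | (2E,6E,8R)-8-(tert-butyldimethylsilyloxy)-3,7,11-trimethyldodeca-2,6,10-trien-1-yl acetate | CC(=O)OC/C=C(C)/CC/C=C(C)/[C@H](O[Si](C)(C)C(C)(C)C)CC=C(C)C | intermediate
11 | (2E,6E,8R)-8-(tert-butyldimethylsilyloxy)-3,7,11-trimethyldodeca-2,6,10-trien-1-ol | OC/C=C(C)/CC/C=C(C)/[C@H](O[Si](C)(C)C(C)(C)C)CC=C(C)C | intermediate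
12 | (2E,6E,8R)-8-(tert-butyldimethylsilyloxy)-3,7,11-trimethyldodeca-2,6,10-trienal | O=C/C=C(C)/CC/C=C(C)/[C@H](O[Si](C)(C)C(C)(C)C)CC=C(C)C | intermediate
13 | (3E,7E,9R)-9-(tert-butyldimethylsilyloxy)-4,8,12-trimethyltrideca-1,3,7,11-tetraene | C=C/C=C(C)/CC/C=C(C)/[C@H](O[Si](C)(C)C(C)(C)C)CC=C(C)C | intermediate
14 | bis(3-methylbutan-2-yl)[(3E,7E,9R)-9-(tert-butyldimethylsilyloxy)-4,8,12-trimethyltrideca-3,7,11-trien-1-yl]borane | CC(C)C(C)B(CC/C=C(C)/CC/C=C(C)/[C@H](O[Si](C)(C)C(C)(C)C)CC=C(C)C)C(C)C(C)C | intermediate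
15 | (3E,7E,9R)-9-(tert-butyldimethylsilyloxy)-4,8,12-trimethyltrideca-3,7,11-trien-1-ol | OCC/C=C(C)/CC/C=C(C)/[C@H](O[Si](C)(C)C(C)(C)C)CC=C(C)C | intermediate
16 | (3E,7E,9R)-9-(tert-butyldimethylsilyloxy)-1-iodo-4,8,12-trimethyltrideca-3,7,11-triene | ICC/C=C(C)/CC/C=C(C)/[C@H](O[Si](C)(C)C(C)(C)C)CC=C(C)C | intermediate
17 | lithium (2S)-2-tert-butyl-5-methyl-1,3-dioxol-4-olate | [Li]OC1=C(C)O[C@H](C(C)(C)C)O1 | intermediate
18 | (2S,5R)-2-tert-butyl-5-methyl-5-[(3E,7E,9R)-9-(tert-butyldimethylsilyloxy)-4,8,12-trimethyltrideca-3,7,11-trien-1-yl]-1,3-dioxolan-4-one | C[C@]1(CC/C=C(C)/CC/C=C(C)/[C@H](O[Si](C)(C)C(C)(C)C)CC=C(C)C)O[C@H](C(C)(C)C)OC1=O | intermediate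
19 | (2R,5E,9E,11R)-11-(tert-butyldimethylsilyloxy)-2,6,10,14-tetramethylpentadeca-5,9,13-triene-1,2-diol | C[C@](CO)(CC/C=C(C)/CC/C=C(C)/[C@H](O[Si](C)(C)C(C)(C)C)CC=C(C)C)O | intermediate
20 | (2R,5E,9E,11R)-11-(tert-butyldimethylsilyloxy)-2-hydroxy-2,6,10,14-tetramethylpentadeca-5,9,13-trien-1-yl 4-methylbenzenesulfonate | C[C@](COS(=O)(=O)c1ccc(C)cc1)(CC/C=C(C)/CC/C=C(C)/[C@H](O[Si](C)(C)C(C)(C)C)CC=C(C)C)O | intermediate
21 | (2R)-2-methyl-2-[(3E,7E,9R)-9-(tert-butyldimethylsilyloxy)-4,8,12-trimethyltrideca-3,7,11-trien-1-yl]oxirane | C[C@@]1(CC/C=C(C)/CC/C=C(C)/[C@H](O[Si](C)(C)C(C)(C)C)CC=C(C)C)CO1 | intermediate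
22 | 4-bromo-3,5-dimethylphenol | Cc1cc(O)cc(C)c1Br | starting material
23 | (4-bromo-3,5-dimethylphenoxy)triisopropylsilane | Cc1cc(O[Si](C(C)C)(C(C)C)C(C)C)cc(C)c1Br | intermediate
24 | [4-bromo-3-(bromomethyl)-5-methylphenoxy]triisopropylsilane | Cc1cc(O[Si](C(C)C)(C(C)C)C(C)C)cc(CBr)c1Br | intermediate
25 | [2-bromo-3-methyl-5-(triisopropylsilyloxy)benzyl]magnesium bromide | Cc1cc(O[Si](C(C)C)(C(C)C)C(C)C)cc(C[Mg]Br)c1Br | intermediate
26 | (3R,6E,10E,12R)-1-[2-bromo-3-methyl-5-(triisopropylsilyloxy)phenyl]-12-(tert-butyldimethylsilyloxy)-3,7,11,15-tetramethylhexadeca-6,10,14-trien-3-ol | C[C@](O)(CCc1cc(O[Si](C(C)C)(C(C)C)C(C)C)cc(C)c1Br)CC/C=C(C)/CC/C=C(C)/[C@H](O[Si](C)(C)C(C)(C)C)CC=C(C)C | intermediate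
27 | (2R)-2-[(3E,7E,9R)-9-(tert-butyldimethylsilyloxy)-4,8,12-trimethyltrideca-3,7,11-trien-1-yl]-2,8-dimethyl-6-(triisopropylsilyloxy)-3,4-dihydro-2H-chromene | C[C@@]1(CC/C=C(C)/CC/C=C(C)/[C@H](O[Si](C)(C)C(C)(C)C)CC=C(C)C)CCc2cc(O[Si](C(C)C)(C(C)C)C(C)C)cc(C)c2O1 | intermediate
28 | sargachromanol C, (2R)-2-[(3E,7E,9R)-9-hydroxy-4,8,12-trimethyltrideca-3,7,11-trien-1-yl]-2,8-dimethyl-3,4-dihydro-2H-chromen-6-ol | CC(C)=CC[C@@H](O)/C(C)=C/CC/C(C)=C/CC[C@]1(C)CCc2cc(O)cc(C)c2O1 | target

**Count**

Total steps: 19. Longest linear sequence: 16 steps (geranyl acetate 4 to 28: steps 2–14 and 17–19).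

**Steps most likely to fail**

Step 12 (key alkylation). The basic enolate may dehydroiodinate the homoallylic iodide to the conjugated diene, or decompose before the slow SN2 step takes place. The fallback sets out from tetraene 13 and comes back at diol 19. The terminal alkene of 13 would be hydroborated with 9-BBN (THF, rt) to the B-alkyl-9-borabicyclo[3.3.1]nonane F1. Suzuki–Miyaura coupling of F1 with 2-bromoprop-2-en-1-ol [Pd(dppf)Cl2, K3PO4, DMF/THF/H2O] would give the 2-substituted allylic alcohol F2. Sharpless asymmetric epoxidation [Ti(OiPr)4, D-(−)-diisopropyl tartrate, t-BuOOH, 4 Å sieves, CH2Cl2, −20 °C] acts on the only allylic alcohol present and should set the quaternary centre in the (R)-epoxy alcohol F3. LiAlH4 then opens the oxirane at its CH2 terminus, turning that carbon into the C2 methyl group and giving 19. In this variant C2 is set by the tartrate instead of by lactic acid.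

Step 17 (benzyl Grignard and epoxide opening). Magnesium insertion may be accompanied by Wurtz-type homocoupling of the benzylic bromide, and magnesium bromide may rearrange or open the 2,2-disubstituted epoxide before the copper reagent attacks. The fallback sets out from diol 19 and benzylic bromide 24 and comes back at 26. C3–C4 is made by olefination and chemoselective reduction instead. Oxidation of the primary alcohol of 19 (TEMPO, PhI(OAc)2, CH2Cl2) would give the α-hydroxy aldehyde F4, which has no α-hydrogen and so cannot epimerise. 24 and PPh3 (toluene, 80 °C) give the benzylic phosphonium bromide F5. Its ylide (NaN(SiMe3)2, THF, two equivalents) would condense with F4 in a Wittig reaction to the styrenyl alkene F6 as an E/Z mixture. Diimide (2-nitrobenzenesulfonyl hydrazide, Et3N, CH2Cl2) reduces this 1,2-disubstituted alkene much faster than the trisubstituted ones and leaves the aryl bromide intact, giving 26.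

Step 18 (aryl C–O ring closure). C–O reductive elimination from the hindered, electron-rich arylpalladium alkoxide may be slower than protodebromination. The fallback sets out from 26 and comes back at the target 28. The ring is closed on a quinone carbonyl instead of by cross-coupling.
- Deprotonation of the tertiary alcohol (MeLi), bromine–lithium exchange (t-BuLi, THF, −78 °C), borylation (B(OMe)3) and oxidation (NaBO3·4H2O) would give the phenol F7.
- Bu4NF removes both silyl groups to give the hydroquinone triol F8, which Ag2O (Et2O) oxidises to the benzoquinone F9.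
- With HC(OMe)3 and pyridinium tosylate in MeOH the tertiary hydroxyl adds to the neighbouring quinone carbonyl and gives the cyclic 8a-methoxy ketal F10.
- Reduction of F10 with ascorbic acid (aqueous MeOH) expels methanol and restores the aromatic ring, giving 28. The C2–O bond is never broken, so the configuration at C2 is retained.

Further compounds
F1 | step 12 | 9-[(3E,7E,9R)-9-(tert-butyldimethylsilyloxy)-4,8,12-trimethyltrideca-3,7,11-trien-1-yl]-9-borabicyclo[3.3.1]nonane | B1(CC/C=C(C)/CC/C=C(C)/[C@H](O[Si](C)(C)C(C)(C)C)CC=C(C)C)C2CCCC1CCC2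
F2 | step 12 | 2-[(3E,7E,9R)-9-(tert-butyldimethylsilyloxy)-4,8,12-trimethyltrideca-3,7,11-trien-1-yl]prop-2-en-1-ol | C=C(CO)CC/C=C(C)/CC/C=C(C)/[C@H](O[Si](C)(C)C(C)(C)C)CC=C(C)C
F3 | step 12 | {(2R)-2-[(3E,7E,9R)-9-(tert-butyldimethylsilyloxy)-4,8,12-trimethyltrideca-3,7,11-trien-1-yl]oxiran-2-yl}methanol | OC[C@]1(CC/C=C(C)/CC/C=C(C)/[C@H](O[Si](C)(C)C(C)(C)C)CC=C(C)C)CO1
F4 | step 17 | (2R,5E,9E,11R)-11-(tert-butyldimethylsilyloxy)-2-hydroxy-2,6,10,14-tetramethylpentadeca-5,9,13-trienal | C[C@](C=O)(CC/C=C(C)/CC/C=C(C)/[C@H](O[Si](C)(C)C(C)(C)C)CC=C(C)C)O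
F5 | step 17 | {[2-bromo-3-methyl-5-(triisopropylsilyloxy)phenyl]methyl}triphenylphosphonium bromide | Cc1cc(O[Si](C(C)C)(C(C)C)C(C)C)cc(C[P+](c2ccccc2)(c2ccccc2)c2ccccc2)c1Br.[Br-]
F6 | step 17 | (3R,6E,10E,12R)-1-[2-bromo-3-methyl-5-(triisopropylsilyloxy)phenyl]-12-(tert-butyldimethylsilyloxy)-3,7,11,15-tetramethylhexadeca-1,6,10,14-tetraen-3-ol (1E/1Z mixture) | C[C@](O)(C=Cc1cc(O[Si](C(C)C)(C(C)C)C(C)C)cc(C)c1Br)CC/C=C(C)/CC/C=C(C)/[C@H](O[Si](C)(C)C(C)(C)C)CC=C(C)C
F7 | step 18 | 2-[(3R,6E,10E,12R)-12-(tert-butyldimethylsilyloxy)-3-hydroxy-3,7,11,15-tetramethylhexadeca-6,10,14-trien-1-yl]-6-methyl-4-(triisopropylsilyloxy)phenol | C[C@](O)(CCc1cc(O[Si](C(C)C)(C(C)C)C(C)C)cc(C)c1O)CC/C=C(C)/CC/C=C(C)/[C@H](O[Si](C)(C)C(C)(C)C)CC=C(C)C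
F8 | step 18 | 2-[(3R,6E,10E,12R)-3,12-dihydroxy-3,7,11,15-tetramethylhexadeca-6,10,14-trien-1-yl]-6-methylbenzene-1,4-diol | C[C@](O)(CCc1cc(O)cc(C)c1O)CC/C=C(C)/CC/C=C(C)/[C@H](O)CC=C(C)C
F9 | step 18 | 2-[(3R,6E,10E,12R)-3,12-dihydroxy-3,7,11,15-tetramethylhexadeca-6,10,14-trien-1-yl]-6-methylcyclohexa-2,5-diene-1,4-dione | C[C@](O)(CCC1=CC(=O)C=C(C)C1=O)CC/C=C(C)/CC/C=C(C)/[C@H](O)CC=C(C)C
F10 | step 18 | (2R)-2-[(3E,7E,9R)-9-hydroxy-4,8,12-trimethyltrideca-3,7,11-trien-1-yl]-8a-methoxy-2,8-dimethyl-2,3,4,8a-tetrahydro-6H-chromen-6-one (both C8a epimers) | C[C@@]1(CC/C=C(C)/CC/C=C(C)/[C@H](O)CC=C(C)C)CCC2=CC(=O)C=C(C)C2(OC)O1
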